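The rate constants are made up; what happens was integrated by code.

Four vessels, a closed flask, a dosed flask and two continuous tanks, take the same charge:

the same everywhere: substrate 0.20 M; free catalyst 20 mM
- green: reagent 0.220 M; time 12 min; everything together in a closed stirred flask, run for 12 min
- violet: reagent 0.220 M (fed, over 12.0 min); time 12 min; a stirred flask in which reagent is dosed at a steady rate over 12.0 min without added volume, worked up at 12 min
- teal: reagent 0.220 M; a single well-mixed tank run continuously and read at steady state, 12 min in it on average
- amber: reagent 0.220 M; a single well-mixed tank run continuously and read at steady state, 120 min in it on average

- the set-up with the highest amount of open intermediate at the outlet or at the end, in percent of the substrate put in ("none" if the first two lie within 2 percentage points) (green / violet / teal / amber / none)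
- amount of open intermediate at the outlet or at the end, in percent of the substrate put in, green
- amount of open intermediate at the outlet or at the end, in percent of the substrate put in, violet
- amount of open intermediate at the outlet or at the end, in percent of the substrate put in, teal
- amount of open intermediate at the outlet or at the end, in percent of the substrate put in, amber

- where a step has two of a species, its rate is k times that concentration squared, and two are used at each turn
- the stated concentrations are those of everything mixed, before any reaction; amounts are the same in each set-up
- the feed brings no volume worth counting
- run time (green): 12 min

    substrate + free catalyst → free catalyst + open intermediate (k1 = 5.0 /M/min)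
    free catalyst + open intermediate ⇌ catalyst intermediate (K2 = 13 /M, k2 = 76 /M/min)
    reagent + catalyst intermediate → free catalyst + target (k3 = 1.9 /M/min)
    substrate + reagent → uncatalysed product (k4 = 0.035 /M/min)
    target ⇌ isomer of the product (K5 = 0.38, k5 = 0.025 /min)
    2 free catalyst ⇌ resting dimer, settled at all times (K6 = 46 /M)

Substrate on free catalyst fills the open intermediate with constant 5.0 /M/min. Free catalyst then binds it as catalyst intermediate, which falls back at 5.85 /min but goes on with charged reagent at 0.418 /min, a pre-equilibrium. The return number, back runs per forward passage, is therefore 14.0. The forward rate constant of binding, divided by one plus that number, gives 5.07 /M/min, the capture constant.

Filling and capture both run on free catalyst, so c(open intermediate) follows two consecutive first-order steps on the clock c(free catalyst) times time. A first round counts the pairing to the off-cycle resting dimer as the one sink of free catalyst, which leaves 10.3 mM free, and this reckoning then gives green 33.1 %. Putting that amount back as a binder, with 1.86 as the linear term of the catalyst balance, leaves 7.76 mM free and a filling number of 0.466.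

Green then stands near 29.1 %. Violet, taken with reagent averaging half its charge and so a capture constant of half the value, stands near 32.9 %. In teal, each exponential becomes one over one plus the number, which gives 21.6 %.

Amber, with a filling number of 4.66, gives 14.4 % on charged reagent. In this reckoning, substrate gone beyond the open intermediate takes reagent with it, which leaves 0.0841 M. That gives 28.5 %, then 0.112 M, and finally 23.5 %.

The reckoning ranks violet first.

The forecast names violet, with 28.5 % for green, 32.5 % for violet, 21 % for teal and 22.5 % for amber, on the ground that “Dosing the reagent slowly starves the drain”.

The simulation gives violet as best, with 28.6 % for green, 31.6 % for violet, 20.8 % for teal and 22.1 % for amber.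

The back run of catalyst intermediate is the main reason for the level in teal: struck out, teal falls from 20.8 % to 3.84 %. Without it the capture constant returns to 76 /M/min, and the tank expression gives 3.93 %. For the violet flask charged with 0.012 M of free catalyst, the same balance reckons 5.14 mM free, and the same capture constant then gives 24.5 %. That neighbouring flask stood at 25.7 %.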